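Start from the slowness of the green run, which is the asked flask followed so far: after 10.0 h the reading is still 81.2% of its starting material.

- green: starting material 0.20 M; reagent 0.80 M; initiator 20 mM; the very flask that is asked about, followed so far
- flask: starting material 0.20 M; reagent 0.800 M; initiator 20 mM; time 2.0 d

green run (percent of the starting material charged)

| time / h | side product / % | target / % | first chain carrier / % | starting material / % |
|---|---|---|---|---|
| 0.833 | 0 | 1.0 | 0 | 98.5 |
| 1.33 | 0 | 2.7 | 0.1 | 97.6 |
| 2.00 | 0 | 3.6 | 0 | 96.6 |
| 2.50 | 0 | 4.7 | 0 | 95.1 |
| 4.00 | 0 | 7.4 | 0.3 | 91.9 |
| 6.00 | 0.8 | 10.5 | 0 | 88.8 |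
| 10.0 | 2.3 | 16.9 | 0 | 81.2 |

(scatter of a reading: 0.3 percentage points)

- percentages count the starting material that a species holds: one side product counts as two

1. the largest share of what was charged as starting material, at 2.0 d belongs to (first chain carrier / target / side product / starting material)
2. the largest share itself, whichever of these holds it, in percent of the starting material charged

How much starting material stays in this flask? Work with the fraction left: take minus its logarithm and divide by the time. This loss constant (a pseudo-first-order constant) comes to 0.0208 h⁻¹ at 10.0 h and 0.0211 h⁻¹ at 4.00 h, so hold it steady. My reckoning then leaves 36.8% at 2.0 d.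

Can target pass that? It must keep more than 0.582 of what has gone, the ratio of left to gone. The green run reads 0.899 at 10.0 h, more than needed, so my reckoning names target, though the side product is growing.

The forecast also gives target, at 45%: “Target is therefore most likely the largest share”.

This flask gives target at 47.3%, with starting material at 32.8%, below the reckoned 36.8%, and side product at 17.2%.

initiator → 2 initiating radical (k = 8.40 × 10⁻⁷ s⁻¹); starting material + initiating radical → capped initiator + first chain carrier (k = 17000 M⁻¹ s⁻¹); reagent + first chain carrier ⇌ target + second chain carrier (K = 0.0890, k = 80.0 M⁻¹ s⁻¹); starting material + second chain carrier → by-product + first chain carrier (k = 800 M⁻¹ s⁻¹); 2 first chain carrier → ended chains (k = 5.50 × 10⁷ M⁻¹ s⁻¹); starting material + target → side product (k = 1.60 × 10⁻⁵ M⁻¹ s⁻¹) At 0.723 d this flask makes target 6.31 times faster than it uses it up, each step taken net. By the step from starting material and target to side product, the half-life of target at 2.00 d is 7.6 d, longer than the 2.0 d of this flask. Read the same flask at 12 h: the loss constant leaves 77.9%, and the flask holds 77.5% of its starting material.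

Readings and results are calculated for substances that don't exist; scatter was added.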